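**Retrosynthetic overview**
1. Feature: the only ring is the carbocycle C1–C6. It carries oxygen at C1, C2, C4 and C5, the C19 chain at C3 and H at C6. O2 and O4 flank C3 as in a 2-alkylresorcinol. C1 and C5 each lie ortho to one of these oxygens and para to the other, which is where a resorcinol is formylated and where peroxide most easily exchanges a formyl group for OH.
2. Quinone 24 ⇒ tetrol 23 (aerial oxidation) ⇒ dialdehyde 19. The C1–O and C5–O bonds come from C1–CHO and C5–CHO by a double Dakin oxidation, and both formyl carbons leave as formate.
3. 19 ⇒ 2-alkylresorcinol 17 (double magnesium-mediated ortho-formylation) ⇒ C3–C1' bond from 2-lithiated bis-MOM resorcinol 15 and the C19 bromide 12.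
4. 12 ⇒ C9 bromide 6 (Johnson–Claisen sets E-C14'=C15') plus THP-protected 10-bromodecanol 8, joined at C10'–C11' by copper-catalysed Grignard coupling.
5. Ring order: no ring is formed. The carbocycle is supplied by resorcinol and only its substituents change.

Key step: step 12

Assumption: the target has no stereocentre and is achiral, so the only stereochemical task is the E geometry of C14'=C15'. The quinone is written in the tautomer of the given SMILES (C1 and C4 as C=O), which is degenerate with the alternative one.

Step 1
Reactants: 1 (±)-hept-1-en-3-ol; 2 triethyl orthoacetate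
Product: 4 ethyl (E)-non-4-enoate, via ketene acetal 3 (not isolated)
Conditions: 2 (excess), EtCO2H (cat.), 138 °C, EtOH distilled off
Reagents that add atoms: none
Why: Johnson orthoester Claisen rearrangement, in which acid-catalysed exchange gives ketene acetal 3 and its chair [3,3] transition state holds the butyl group equatorial, so the new C=C should form with high E selectivity while the carbinol centre of racemic 1 is erased.

Step 2
Reactants: 4 ethyl (E)-non-4-enoate
Product: 5 (E)-non-4-en-1-ol
Conditions: LiAlH4, Et2O, 0 °C to rt; aqueous NaOH work-up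
Reagents that add atoms: none
Why: Hydride reduction of an ester to the primary alcohol, which does not touch an isolated dialkyl alkene.

Step 3
Reactants: 5 (E)-non-4-en-1-ol
Product: 6 (E)-1-bromonon-4-ene
Conditions: CBr4, PPh3, CH2Cl2, 0 °C
Reagents that add atoms: carbon tetrabromide, BrC(Br)(Br)Br
Why: Appel bromination, an SN2 displacement of an alkoxyphosphonium ion under neutral conditions, so neither the position nor the geometry of the alkene should change.

Step 4
Reactants: 7 10-bromodecan-1-ol
Product: 8 2-(10-bromodecoxy)oxane (THP ether, racemic at the acetal carbon)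
Conditions: 3,4-dihydro-2H-pyran, PPTS (cat.), CH2Cl2, rt
Reagents that add atoms: 3,4-dihydro-2H-pyran, C1CC=COC1
Why: Acid-catalysed addition of the alcohol to the enol ether (THP protection) masks the OH that would quench the Grignard reagent of step 5, and the irrelevant acetal centre is removed again in step 6.

Step 5
Reactants: 6 (E)-1-bromonon-4-ene; 8 2-(10-bromodecoxy)oxane
Product: 10 2-[(E)-nonadec-14-enoxy]oxane, via non-4-enylmagnesium bromide 9 (not isolated)
Conditions: 6 (slight excess), Mg, THF, 40 °C; then 8, Li2CuCl4 (3 mol %), NMP, THF, −10 °C to rt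
Reagents that add atoms: none
Why: Copper-catalysed (Kochi-type) sp3–sp3 coupling of a primary Grignard reagent with a primary bromide forms C10'–C11', the pent-4-enyl-type organometallic has no fast cyclisation path, and surplus 9 ends as volatile nonene that is easy to remove.

Step 6
Reactants: 10 2-[(E)-nonadec-14-enoxy]oxane
Product: 11 (E)-nonadec-14-en-1-ol
Conditions: p-TsOH·H2O (cat.), MeOH–THF, rt
Reagents that add atoms: none
Why: Acid-catalysed transacetalisation passes the THP group to methanol under conditions far too mild to protonate the alkene.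

Step 7
Reactants: 11 (E)-nonadec-14-en-1-ol
Product: 12 (E)-19-bromononadec-5-ene (the nonadec-14-enyl bromide)
Conditions: CBr4, PPh3, CH2Cl2, 0 °C
Reagents that add atoms: carbon tetrabromide, BrC(Br)(Br)Br
Why: Appel bromination as in step 3, neutral and SN2 in character, so it is compatible with the remote E alkene.

Step 8
Reactants: 13 resorcinol
Product: 14 1,3-bis(methoxymethoxy)benzene
Conditions: MOMCl, i-Pr2NEt, CH2Cl2, 0 °C to rt
Reagents that add atoms: chloromethyl methyl ether, COCCl
Why: Double O-alkylation of the phenols gives MOM ethers, chosen because they direct lithiation strongly and later leave under mild acid, whereas methyl ethers would need a Lewis acid that endangers the alkene.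

Step 9
Reactants: 14 1,3-bis(methoxymethoxy)benzene; 12 (E)-19-bromononadec-5-ene
Product: 16 1,3-bis(methoxymethoxy)-2-[(E)-nonadec-14-enyl]benzene, via 2-lithio arene 15 (not isolated)
Conditions: 14 (slight excess), n-BuLi, THF, 0 °C to rt; then 12, DMPU, 0 °C to 40 °C
Reagents that add atoms: none
Why: Directed ortho-metalation, in which the two OMOM groups cooperate to place lithium on the carbon between them (C3 of the overview), followed by SN2 alkylation with the primary bromide to form C3–C1'.

Step 10
Reactants: 16 1,3-bis(methoxymethoxy)-2-[(E)-nonadec-14-enyl]benzene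
Product: 17 2-[(E)-nonadec-14-enyl]benzene-1,3-diol
Conditions: HCl (cat.), MeOH–THF, 45 °C
Reagents that add atoms: none
Why: Acid-catalysed acetal cleavage in methanol traps the methoxymethyl cation as dimethoxymethane and frees both phenols without protonating the isolated alkene.

Step 11
Reactants: 17 2-[(E)-nonadec-14-enyl]benzene-1,3-diol
Product: 19 4,6-dihydroxy-5-[(E)-nonadec-14-enyl]benzene-1,3-dicarbaldehyde, via monoaldehyde 18 (not isolated)
Conditions: anhydrous MgCl2 (excess), Et3N (excess), (CH2O)n (large excess), MeCN–THF, reflux; 1 M HCl work-up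
Reagents that add atoms: paraformaldehyde (as formaldehyde), C=O
Why: Casnati–Skattebøl ortho-formylation run twice, in which each magnesium phenoxide delivers coordinated formaldehyde to its only free ortho carbon (C1, then C5; C3 is blocked by the chain and C6 is ortho to no oxygen) and an Oppenauer-type hydride transfer to a second formaldehyde gives the aldehyde, the second round matching the known formylation of 4-hydroxybenzaldehyde-type phenols and the amine-buffered medium leaving the alkene alone.

Step 12
Reactants: 19 4,6-dihydroxy-5-[(E)-nonadec-14-enyl]benzene-1,3-dicarbaldehyde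
Product: 23 3-[(E)-nonadec-14-enyl]benzene-1,2,4,5-tetrol, via formyl aryl formate 20 (not isolated), via trihydroxybenzaldehyde 21 (not isolated), via trihydroxyphenyl formate 22 (not isolated)
Conditions: 30% H2O2 (about 2.2 equiv, slow addition), 1 M NaOH (6 equiv), degassed THF–H2O, Ar, 0 to 10 °C; Na2SO3 quench, degassed 1 M HCl, EtOAc extraction under Ar, crude product used at once
Reagents that add atoms: hydrogen peroxide, OO
Why: This is a Dakin oxidation carried out on both formyl groups of one ring: hydroperoxide anion adds to each C=O and the tetrahedral adduct collapses by a 1,2-shift of the ring carbon (C1, then C5) from carbon to peroxide oxygen with loss of hydroxide, giving aryl formates 20 and 22 that are saponified at once. The closest known reaction is the Dakin oxidation of 2,4-dihydroxybenzaldehydes to benzene-1,2,4-triols, and here each migrating carbon again has one ortho and one para phenoxide, the pattern in which migration is fastest. No ring is closed and no stereocentre is created, so the step only makes the C1–O and C5–O bonds and expels the two placeholder carbons as formate. The first selectivity needed is aldehyde over the C14'=C15' alkene, and it is secured because HOO− is a nucleophilic oxidant that does not epoxidise an unactivated dialkyl alkene and because formate cannot become performic acid at high pH. The second need is survival of the very electron-rich species 21 and 23, which is addressed by excluding air, keeping the mixture cold, limiting peroxide to little more than two equivalents and destroying the remainder before acidification. THF keeps the soap-like sodium salts dissolved so that both oxidations run in one phase.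

Step 13
Reactants: 23 3-[(E)-nonadec-14-enyl]benzene-1,2,4,5-tetrol
Product: 24 2,5-dihydroxy-3-[(E)-nonadec-14-enyl]cyclohexa-2,5-diene-1,4-dione (target)
Conditions: air, 1 M NaOH, THF–H2O, rt; then 1 M HCl to pH 2; recrystallisation (EtOH)
Reagents that add atoms: none
Why: Base-promoted autoxidation of a hydroquinone, known to be fast for 1,2,4,5-tetrahydroxybenzenes, stops at the dihydroxyquinone because its dianion is a doubly vinylogous carboxylate and a thermodynamic sink, and crystallisation of the acidified solid gives a last chance to remove traces of Z isomer.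

**Compound list**
1 | (±)-hept-1-en-3-ol | CCCCC(O)C=C | starting material
2 | triethyl orthoacetate | CC(OCC)(OCC)OCC | starting material
3 | 3-[(1-ethoxyethenyl)oxy]hept-1-ene (racemic ketene acetal) | CCCCC(C=C)OC(=C)OCC | intermediate (not isolated)
4 | ethyl (E)-non-4-enoate | CCCC/C=C/CCC(=O)OCC | intermediate
5 | (E)-non-4-en-1-ol | CCCC/C=C/CCCO | intermediate
6 | (E)-1-bromonon-4-ene | CCCC/C=C/CCCBr | intermediate
7 | 10-bromodecan-1-ol | OCCCCCCCCCCBr | starting material
8 | 2-(10-bromodecoxy)oxane | BrCCCCCCCCCCOC1CCCCO1 | intermediate
9 | [(E)-non-4-enyl]magnesium bromide | CCCC/C=C/CCC[Mg]Br | intermediate (not isolated)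
10 | 2-[(E)-nonadec-14-enoxy]oxane | CCCC/C=C/CCCCCCCCCCCCCOC1CCCCO1 | intermediate
11 | (E)-nonadec-14-en-1-ol | CCCC/C=C/CCCCCCCCCCCCCO | intermediate
12 | (E)-19-bromononadec-5-ene | CCCC/C=C/CCCCCCCCCCCCCBr | intermediate
13 | resorcinol | Oc1cccc(O)c1 | starting material
14 | 1,3-bis(methoxymethoxy)benzene | COCOc1cccc(OCOC)c1 | intermediate
15 | 2-lithio-1,3-bis(methoxymethoxy)benzene | COCOc1cccc(OCOC)c1[Li] | intermediate (not isolated)
16 | 1,3-bis(methoxymethoxy)-2-[(E)-nonadec-14-enyl]benzene | CCCC/C=C/CCCCCCCCCCCCCc1c(OCOC)cccc1OCOC | intermediate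
17 | 2-[(E)-nonadec-14-enyl]benzene-1,3-diol | CCCC/C=C/CCCCCCCCCCCCCc1c(O)cccc1O | intermediate
18 | 2,4-dihydroxy-3-[(E)-nonadec-14-enyl]benzaldehyde | CCCC/C=C/CCCCCCCCCCCCCc1c(O)ccc(C=O)c1O | intermediate (not isolated)
19 | 4,6-dihydroxy-5-[(E)-nonadec-14-enyl]benzene-1,3-dicarbaldehyde | CCCC/C=C/CCCCCCCCCCCCCc1c(O)c(C=O)cc(C=O)c1O | intermediate
20 | 5-formyl-2,4-dihydroxy-3-[(E)-nonadec-14-enyl]phenyl formate | CCCC/C=C/CCCCCCCCCCCCCc1c(O)c(OC=O)cc(C=O)c1O | intermediate (not isolated)
21 | 2,4,5-trihydroxy-3-[(E)-nonadec-14-enyl]benzaldehyde | CCCC/C=C/CCCCCCCCCCCCCc1c(O)c(O)cc(C=O)c1O | intermediate (not isolated)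
22 | 2,4,5-trihydroxy-3-[(E)-nonadec-14-enyl]phenyl formate | CCCC/C=C/CCCCCCCCCCCCCc1c(O)c(O)cc(OC=O)c1O | intermediate (not isolated)
23 | 3-[(E)-nonadec-14-enyl]benzene-1,2,4,5-tetrol | CCCC/C=C/CCCCCCCCCCCCCc1c(O)c(O)cc(O)c1O | intermediate
24 | 2,5-dihydroxy-3-[(E)-nonadec-14-enyl]cyclohexa-2,5-diene-1,4-dione | CCCC/C=C/CCCCCCCCCCCCCC1=C(O)C(=O)C=C(O)C1=O | target

**Totals**
Total step count: 13.
Longest linear sequence: 11 steps (1, 2, 3, 5, 6, 7, 9, 10, 11, 12, 13).

**Steps most likely to fail**

Step 12 (double Dakin).
- Risk: the half-converted, hydroquinone-like ring may be oxidised before the second formyl group has migrated. Peroxide would then attack the electrophilic quinone and cleave the ring, and the peroxide lost on this path would leave the second migration incomplete. Early oxidation of the fully converted ring is harmless, since it only anticipates step 13.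
- Fallback: it sets out from 12 and returns at 24, and the oxygen pattern is bought instead of made. Commercial 1,2,4,5-tetramethoxybenzene is lithiated (n-BuLi, THF, 0 °C to rt) to 3-lithio-1,2,4,5-tetramethoxybenzene F1. This is alkylated with bromide 12 to 1,2,4,5-tetramethoxy-3-[(E)-nonadec-14-enyl]benzene F2. Oxidative demethylation with ceric ammonium nitrate (MeCN–H2O, 0 °C), which spares isolated alkenes, should give 2,5-dimethoxy-3-[(E)-nonadec-14-enyl]cyclohexa-2,5-diene-1,4-dione F3. Hydrolysis of its two vinylogous ester groups (aq NaOH, EtOH, then HCl) leads to 24.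

Step 11 (double formylation).
- Risk: the reaction may stall after the first formylation, because the first formyl group lowers the electron density at C5 and ties magnesium up in a chelate. Slow methoxymethylation of the ring may also occur on prolonged heating with formaldehyde.
- Fallback: it sets out from 16 and returns at 19, and the formyl groups are brought in through carbanions instead of phenoxides. Ring bromination of the doubly activated arene with NBS (2 equiv, MeCN, 0 °C, dark) is expected to outrun attack on the isolated alkene. It should give 1,5-dibromo-2,4-bis(methoxymethoxy)-3-[(E)-nonadec-14-enyl]benzene F4. Double bromine–lithium exchange (n-BuLi, THF–Et2O, −78 °C) gives 1,5-dilithio-2,4-bis(methoxymethoxy)-3-[(E)-nonadec-14-enyl]benzene F5. A DMF quench then gives 4,6-bis(methoxymethoxy)-5-[(E)-nonadec-14-enyl]benzene-1,3-dicarbaldehyde F6. Removal of the MOM groups (HCl, MeOH–THF, then aqueous work-up) gives 19.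

Step 9 (aryllithium alkylation).
- Risk: substitution by the hindered, aggregated aryllithium may be slow, so that E2 loss of HBr from the chain and protonation of the aryllithium compete.
- Fallback: it sets out from 15 and 12 and returns at 16, and the polarity of the C3–C1' bond formation is reversed. Aryllithium 15 is quenched with iodine to 2-iodo-1,3-bis(methoxymethoxy)benzene F7. Bromide 12 is converted by zinc insertion (Zn dust, cat. I2, DMA, 80 °C) into [(E)-nonadec-14-enyl]zinc bromide F8. The two are joined by a Negishi sp3–sp2 coupling (Pd(OAc)2, SPhos, THF–DMA, rt to 50 °C) to give 16.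

**Further compounds**
F1 | step 12 | 3-lithio-1,2,4,5-tetramethoxybenzene | COc1cc(OC)c(OC)c([Li])c1OC
F2 | step 12 | 1,2,4,5-tetramethoxy-3-[(E)-nonadec-14-enyl]benzene | CCCC/C=C/CCCCCCCCCCCCCc1c(OC)c(OC)cc(OC)c1OC
F3 | step 12 | 2,5-dimethoxy-3-[(E)-nonadec-14-enyl]cyclohexa-2,5-diene-1,4-dione | CCCC/C=C/CCCCCCCCCCCCCC1=C(OC)C(=O)C=C(OC)C1=O
F4 | step 11 | 1,5-dibromo-2,4-bis(methoxymethoxy)-3-[(E)-nonadec-14-enyl]benzene | CCCC/C=C/CCCCCCCCCCCCCc1c(OCOC)c(Br)cc(Br)c1OCOC
F5 | step 11 | 1,5-dilithio-2,4-bis(methoxymethoxy)-3-[(E)-nonadec-14-enyl]benzene | CCCC/C=C/CCCCCCCCCCCCCc1c(OCOC)c([Li])cc([Li])c1OCOC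
F6 | step 11 | 4,6-bis(methoxymethoxy)-5-[(E)-nonadec-14-enyl]benzene-1,3-dicarbaldehyde | CCCC/C=C/CCCCCCCCCCCCCc1c(OCOC)c(C=O)cc(C=O)c1OCOC
F7 | step 9 | 2-iodo-1,3-bis(methoxymethoxy)benzene | COCOc1cccc(OCOC)c1I
F8 | step 9 | [(E)-nonadec-14-enyl]zinc bromide | CCCC/C=C/CCCCCCCCCCCCC[Zn]Br
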